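For 5.0 h at constant temperature, substrate stood with partner in two flasks, gamma and zeta, which differ in c(partner).

all flasks: substrate 0.10 M

| flask | partner | remark | time |
|---|---|---|---|
| Saturday's | 0.23 M | run made earlier |  |
| Monday's | 0.30 M | run made earlier |  |
| gamma | 0.180 M |  | 5.0 h |
| zeta | 0.270 M |  | 5.0 h |

- Saturday's (time / h: substrate / %, product / %): 0.417: 86, 7; 1.00: 72, 21; 2.00: 55, 28; 5.00: 38, 45
- Monday's (time / h: substrate / %, product / %): 1.33: 60, 24; 2.50: 43, 39; 4.00: 32, 49; 5.00: 30, 52

(readings scatter by 2 percentage points)

* part of the substrate that has reacted at the end, gamma
* part of the substrate that has reacted at the end, zeta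
* what raising the concentration of partner from its lowest to its highest value here does to the part of the substrate that has reacted (changes below 5 percentage points count as none) (no change / it rises / it falls)

- what has gone from substrate into another species counts as reacted, even if it can come back

Every run charged the same c(substrate), and substrate is the limiting reagent by charge. Gamma has 0.900 M·h, and I called this charged c(partner) times time the exposure. I read the reacted part against it, taking 100 minus substrate. Gamma's exposure lies between Monday's 0.750 M·h and Saturday's 1.15 M·h, and joining those two readings gave me 58.9%. Zeta's 1.35 M·h lies between Monday's 1.20 M·h and 1.50 M·h, which gave me 69.0%. That is a rise of 10 percentage points, more than the 5 points that counts.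

The forecast gave 55% for gamma, lower than mine, and 67% for zeta, lower than mine too, with the trend it rises. It added: “Gamma is a modest extrapolation, so it is less certain”.

The flasks gave 57.2% for gamma and 67.7% for zeta, and the answer on the trend is it rises, by 10 points.

    substrate + partner ⇌ intermediate (K = 7.70 M⁻¹, k = 3.40 × 10⁻⁴ M⁻¹ s⁻¹)
    intermediate ⇌ product + by-product (K = 0.220 M, k = 0.00180 s⁻¹)
    substrate + by-product ⇌ idle adduct, settled at all times (K = 7.10 M⁻¹)
    2 partner → homo dimer (k = 6.10 × 10⁻⁵ M⁻¹ s⁻¹)

In gamma, half of the turnover of substrate into intermediate up to 5.0 h was done by 1.51 h, and half of intermediate into product and by-product by 1.49 h. At the end, 53.1% of the partner charge was still free. At 2.50 h gamma's exposure was 0.450 M·h, close to Saturday's 0.460 M·h at 2.00 h, and substrate stood at 58.1% against the 55% read there.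

Gamma read at 12 h has an exposure of 2.16 M·h, past Monday's last, so no two readings enclose it, and I took the reacted part at Monday's last reading, about 70.0%, as my estimate. The simulation gave 70.1%.

(The data are simulated for substances that don't exist; scatter was added.)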